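Remark (assumption): the titanium catalyst made from (R)-BINOL is taken to give the (2R)-α-hydroxy ester in the glyoxylate-ene step, as it does with simple 1,1-disubstituted alkenes; if the substrate reversed this sense, (S)-BINOL would be used and nothing else would change.

## Structural features

The target is a cis-fused decalin, numbered here as a cadinane. Ring A is C1–C6 (C3 acetoxy, C4 methyl C15, C4=C5) and ring B is C1, C6, C7, C8, C9, C10. C7 carries the α-methylene acid C11(=C13)–C12O2H, C10 carries methyl C14 and a hydroxyl, and the C8 oxygen is esterified with (E)-4-hydroxy-2-(hydroxymethyl)but-2-enoic acid. Five of the six stereocentres are contiguous (C10–C1–C6–C7–C8) and C3 stands 1,3 to C1. If the face carrying H-1 and H-6 is called α, the C7 side chain, the C8 oxygen and the C10 methyl are α, while the C10 hydroxyl and the C3 acetoxy group are β (1R,3S,6R,7S,8S,10S). Fragile groups are the α-methylene acid (a Michael acceptor that lactonises with a free cis C8 hydroxyl), the allylic acetate, the tertiary alcohol, and three different esters that must survive beside a free acid. The real difficulty is the C6–C7 bond between the ring-fusion carbon and the carbon bearing the acrylate, with control of C6, C7 and C8, followed by acylation of the hindered C8 oxygen. The key step exploits the fact that ring A, with its C3 oxygen, C4 methyl, C4=C5 alkene and C1 substituent, is (S)-carvone, and that C6 is the γ-carbon of that enone next to C1, so an extended enolate can close ring B onto a tethered 2-(bromomethyl)enoate and leave the α-methylene ester behind. The closure places the C8 oxygen trans to the acrylate whereas the target has it cis, so C8 is carried as its epimer and inverted when the side chain is attached.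

## Logic of the disconnections

26 ⇒ 24 (through 25). The bonds cut are the alkyl–oxygen bond of the C12 ester and the two acetal C–O bonds of the side chain. The acid and the diol are the most polar and reactive functions, so they stay masked until the end and every earlier compound is neutral. The forward step must remove both groups without touching the acetate, the C8 ester or the tertiary alcohol: fluoride for the silylethyl ester, then weak aqueous acid for the acetal.

24 ⇒ 18 + 23. The bond cut is C8–O of the side-chain ester. Forming it by displacement at C8 joins the two fragments and at the same time inverts the 8-epi centre, and C8 never carries a free hydroxyl cis to the C12 ester. The demand is an SN2 reaction at a hindered ring carbon beside an untouched tertiary alcohol.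

23 ⇒ 21 ⇒ 20 ⇒ 19 (through 22). The bonds cut are the vinyl C–CO2H bond, the acetal C–O bonds, and the C–Sn and C–H bonds across the alkene. A symmetrical alkyne removes any regiochemical question and syn addition fixes the alkene geometry. The demand is retention of geometry at the vinyl metal.

18 ⇒ 17 ⇒ 16 ⇒ 14 (through 15). The bonds cut are O–Si at C8 and C10–C14, and the C10 carbonyl is traced back to the C10 methylene. The C10 carbinol is made by addition to a ketone from the convex face while the C8 oxygen is still equatorial and silylated, so it must precede the inversion at C8. The demands are cleavage of one alkene out of three and a methyl nucleophile that spares two esters.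

14 ⇒ 13 ⇒ 12. The bonds cut are the acetyl C–O bond and C3–H. The C3 oxygen is the carbonyl oxygen of the chiral-pool ring, so only its oxidation level and configuration have to be set. The demand is a 1,2-reduction from the open face that leaves the unsaturated ester alone.

12 ⇒ 10 (through 11). The bond cut is C6–C7. This single cut opens ring B, removes two stereocentres and returns the α-methylene ester to an allylic bromide. The forward step must react through C6 and not through C2, and it must translate the C1 and C8 centres into C6 and C7.

10 ⇒ 9 ⇒ 8 + 2, and 2 ⇒ 1. The cuts are C13–Br (with allylic transposition of the oxygen from C7) and C7–C11. An aldehyde and an acrylate give the whole electrophilic arm in two steps. The demand is that the α-silyloxy aldehyde keeps its configuration.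

8 ⇒ 7 ⇒ 6 ⇒ 5. No skeletal bond is cut; the ester is taken to the aldehyde and the hydroxyl is protected. Because the ester cannot be reduced beside the enone, both carbonyls are reduced and both alcohols are re-oxidised.

5 ⇒ 3 + 4. The bond cut is C8–C9. An ene reaction at the isopropenyl group attaches C7 and C8 to the terpene and creates the C8 carbinol in one atom-economic step. The demand is catalyst control of a centre that lies 1,4 to the existing one.

## Other disconnections considered

Alternative 1: Biomimetic transannular cyclization. The cut removes C1–C6 and the C10–O bond together and leads from decalin A2 back to the ten-membered triene A1 (a germacrene-type 1(10),5-diene with a C4 exocyclic methylene). In the forward step acid in a wet solvent would protonate the C4 methylene, the C1=C10 alkene would attack C6 of the C4–C5–C6 allyl cation across the ring, and water would add at C10.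
- In its favour: both rings, C1, C6 and C10 arise in one operation, the C10 carbinol needs no ketone and methyl nucleophile, and C8 can be carried in its natural configuration. On these three points it is better than the chosen plan.
- Against it: A1 is itself a hard target (a stereodefined medium ring with three stereocentres). The cation sits next to the C3 silyloxy carbon. Closure can go 1,6 or 5,10. The ring fusion depends on the ring conformer and on the C5=C6 geometry. Elimination competes with water capture, and the silyl ethers and allylic oxygen must survive acid.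
- Comparison: on structure it is more convergent in stereocentres. On mechanism the chosen anionic closure has one competing mode (C2), while the cation has several. On step economy the key step is richer, but reaching A1 should cost clearly more than the six steps from 3 to 10.

Alternative 2: Samarium Reformatsky aldol at C9–C10. The cut is C9–C10, from β-hydroxy ketone A4 back to bromomethyl ketone A3, which carries the C10 acetyl group on C1. In the forward step SmI2 would reduce the C–Br bond to a samarium enolate that adds to the methyl ketone through a chelated chair.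
- In its favour: the conditions are neutral and mild, and the aldol type is well precedented, which makes it the equal of the chosen closure in reliability. C14 is present from the start, so the oxidative cleavage and methyl addition of the chosen plan are not needed (better). The C8 ketone of A4 could be reduced under direction from the C10 hydroxyl to the natural 8α-alcohol (better than an SN2 inversion at a hindered carbon).
- Against it: the bond formed is the easy one. C6–C7 and the C6/C7 pair must already exist in A3 and would have to be set without a ring to control them. C7 in A3 and A4 is α to a ketone and allylic, so it can epimerise or let the methylene move into conjugation. Bromination must find C9 and not C7, and A4 can undergo retro-aldol cleavage.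
- Comparison: on structure the chosen plan puts its ring closure on the difficult bond. On mechanism both are sound. On step economy the saving at C10 is likely spent on building A3.

Alternative 3: Type 2 carbonyl-ene at C8–C9. The cut is C8–C9, from homoallylic alcohol A6 back to aldehyde A5, which keeps the isopropenyl group on C1. In the forward step a Lewis acid such as Me2AlCl would make the terminal isopropenyl carbon attack the C8 aldehyde while a methyl hydrogen is transferred, giving ring B with the C10 methylene.
- In its favour: the isopropenyl group of the terpene is used as it stands. The closure is concerted with no enolate regiochemistry to worry about (better than the chosen step on that point). A6 has the same C10 methylene as 12, so the later steps would be the same (equal). If the chair places the oxygen axial, C8 would come out in the natural configuration and no inversion would be needed (better, if it holds).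
- Against it: as in alternative 2 the C6–C7 bond must be made beforehand, for example by an intermolecular γ-functionalisation of the enone, which is harder than the tethered version. C7 in A5 is α to an aldehyde and allylic, so it is epimerisable under Lewis acid. The C8 configuration is not secured by any strong element.
- Comparison: on structure the chosen plan solves C6–C7 within the ring-forming step and this one leaves it open. On mechanism the ene closure is cleaner in regiochemistry but weaker in stereocontrol at C7 and C8. On step economy the downstream part is equal and the upstream part is longer.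

Key step: step 8

## Route

Step 1
Reactants: 1 acryloyl chloride
Product: 2 2-(trimethylsilyl)ethyl prop-2-enoate
Conditions: 2-(trimethylsilyl)ethanol, Et3N, CH2Cl2, 0 °C
Reagents that add atoms: 2-(trimethylsilyl)ethanol, OCC[Si](C)(C)C
Why: Acylation of a primary alcohol by an acid chloride (ester formation); the amine takes up HCl and the low temperature keeps the acrylate from polymerising.

Step 2
Reactants: 3 (S)-carvone; 4 ethyl glyoxylate
Product: 5 ethyl (2R)-2-hydroxy-4-[(1S)-4-methyl-5-oxocyclohex-3-en-1-yl]pent-4-enoate
Conditions: (R)-BINOL (10 mol%), TiCl2(OiPr)2 (10 mol%), 4 Å MS, CH2Cl2, −30 → 0 °C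
Reagents that add atoms: none
Why: Asymmetric glyoxylate-ene (carbonyl-ene) reaction under a chiral titanium diolate Lewis acid: the isopropenyl group is the only electron-rich ene, the hydrogen is taken from its methyl group through a six-membered transition state so the 1,1-disubstituted alkene is kept, and the catalyst shields one face of the bound aldehyde so that C8 should form as 2R under reagent control.

Step 3
Reactants: 5 ene adduct
Product: 6 ethyl (2R)-2-[(tert-butyldimethylsilyl)oxy]-4-[(1S)-4-methyl-5-oxocyclohex-3-en-1-yl]pent-4-enoate
Conditions: TBSCl, imidazole, DMF, rt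
Reagents that add atoms: tert-butyldimethylsilyl chloride, CC(C)(C)[Si](C)(C)Cl
Why: Standard silylation of a secondary alcohol; the TBS ether tolerates hydride, amine, alkoxide and organometallic reagents and is later removed by HF·pyridine without loss of the silylethyl ester.

Step 4
Reactants: 6 silyloxy ester
Product: 7 (2R)-2-[(tert-butyldimethylsilyl)oxy]-4-[(1S)-5-hydroxy-4-methylcyclohex-3-en-1-yl]pent-4-en-1-ol (both epimers at the ring carbinol carbon)
Conditions: i-Bu2AlH (4.5 equiv), CH2Cl2, −78 → 0 °C; aq. potassium sodium tartrate
Reagents that add atoms: none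
Why: Hydride reduction of both carbonyl groups (ester to primary alcohol, enone to allylic alcohol by 1,2-addition) avoids having to reduce the ester beside the enone; the new ring carbinol centre does not matter because step 5 removes it.

Step 5
Reactants: 7 diol
Product: 8 (2R)-2-[(tert-butyldimethylsilyl)oxy]-4-[(1S)-4-methyl-5-oxocyclohex-3-en-1-yl]pent-4-enal
Conditions: Dess–Martin periodinane (3 equiv), pyridine, CH2Cl2, 0 °C → rt
Reagents that add atoms: none
Why: Dess–Martin oxidation of both alcohols under buffered, non-basic conditions restores the enone and gives the α-silyloxy aldehyde without epimerising C8; the aldehyde is used crude.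

Step 6
Reactants: 8 keto aldehyde; 2 2-(trimethylsilyl)ethyl prop-2-enoate
Product: 9 2-(trimethylsilyl)ethyl (3RS,4R)-4-[(tert-butyldimethylsilyl)oxy]-3-hydroxy-2-methylidene-6-[(1S)-4-methyl-5-oxocyclohex-3-en-1-yl]hept-6-enoate
Conditions: 2 (3 equiv), DABCO (1 equiv), 1,4-dioxane/H2O (1:1), rt
Reagents that add atoms: none
Why: Morita–Baylis–Hillman reaction: DABCO adds to the acrylate and the ammonium enolate attacks the activated α-silyloxy aldehyde, which is far more electrophilic than the ketone, while the α-methyl enone of ring A has no α-hydrogen and cannot serve as donor; the new carbinol centre (C7) forms as a mixture that step 7 erases.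

Step 7
Reactants: 9 Baylis–Hillman alcohol
Product: 10 2-(trimethylsilyl)ethyl (2Z,4R)-2-(bromomethyl)-4-[(tert-butyldimethylsilyl)oxy]-6-[(1S)-4-methyl-5-oxocyclohex-3-en-1-yl]hepta-2,6-dienoate
Conditions: NBS, Me2S, CH2Cl2, 0 °C → rt
Reagents that add atoms: N-bromosuccinimide, BrN1C(=O)CCC1=O
Why: The allylic alcohol is activated as an alkoxysulfonium salt (Corey–Kim-type reagent) and bromide attacks the methylene terminus in SN2′ fashion; as is general for Baylis–Hillman adducts the trisubstituted alkene forms with the C8 substituent trans to the ester, which is the (Z)-bromide.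

Step 8
Reactants: 10 (Z)-2-(bromomethyl)enoate
Product: 12 2-(trimethylsilyl)ethyl (1R,6S,7S,8R)-8-[(tert-butyldimethylsilyl)oxy]-3-oxocadina-4,10(14),11(13)-trien-12-oate, via potassium dienolate 11 (not isolated)
Conditions: KOt-Bu (1.05 equiv), t-BuOH/THF (1:4), 0.01 M, −40 → 0 °C; AcOH quench
Reagents that add atoms: none
Why: tert-Butoxide in tert-butanol deprotonates the ring A enone reversibly, so the enolate population settles on the more stable linear dienolate 11 (O–C3=C4–C5=C6) formed by loss of a C6 proton; its C4 terminus cannot reach the tethered acceptor, so C6 adds to C7 of the (Z)-2-(bromomethyl)enoate and bromide leaves from C13, an intramolecular vinylogous Michael addition–elimination (SN2′ alkylation) that restores the C3 enone and creates the C11=C13 methylene. The closest known reaction type is the base-mediated intramolecular vinylogous alkylation of cyclohexenone extended enolates by tethered Michael acceptors or allylic halides. Ring B closes in the 6-exo-trig mode (C7=C11 is exocyclic to the new ring), whereas direct SN2 attack at C13 would need an eight-membered ring. C6 is controlled by C1: the tether sits equatorially on ring A and the new bond must form along the axis of the C6 p-orbital, which gives the cis ring fusion with H-1 and H-6 on the same face. C7 is controlled by the chair of the forming ring B with the acrylate unit equatorial, reinforced by allylic 1,3-strain: the C8 hydrogen eclipses the C7=C11 bond beside the CH2Br group, so the C8 silyloxy group lies equatorial and trans to the acrylate, which is why C8 is carried in the 8-epi configuration (4R in 10, 8R in 12). The selectivity the step needs is attack through C6 (γ) and not through C2 (α′), which would also give a six-membered ring; only the thermodynamic preference for the linear over the cross-conjugated enolate under proton-exchanging conditions secures it, and kinetic amide bases at low temperature are avoided for that reason. One equivalent of base ends as KBr, so the product is not left in a basic medium that could epimerise C6.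

Step 9
Reactants: 12 cis-fused enone
Product: 13 2-(trimethylsilyl)ethyl (1R,3S,6S,7S,8R)-8-[(tert-butyldimethylsilyl)oxy]-3-hydroxycadina-4,10(14),11(13)-trien-12-oate
Conditions: NaBH4, CeCl3·7H2O, MeOH, −78 °C
Reagents that add atoms: none
Why: Luche reduction: the cerium-activated ketone takes hydride in 1,2-fashion along the axial direction from the open α face (ring B and the axial C6–C7 bond cover the β face), giving the pseudo-equatorial 3β-alcohol, the cis-carveol relationship to C1; the unsaturated ester is inert at −78 °C.

Step 10
Reactants: 13 allylic alcohol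
Product: 14 2-(trimethylsilyl)ethyl (1R,3S,6S,7S,8R)-3-acetoxy-8-[(tert-butyldimethylsilyl)oxy]cadina-4,10(14),11(13)-trien-12-oate
Conditions: Ac2O, pyridine, DMAP (cat.), CH2Cl2, 0 °C → rt
Reagents that add atoms: acetic anhydride, CC(=O)OC(C)=O
Why: Acylation of the only free hydroxyl installs the C3 acetate of the target and also deactivates the ring A alkene towards the osmylation that follows.

Step 11
Reactants: 14 allylic acetate
Product: 16 2-(trimethylsilyl)ethyl (1R,3S,6R,7S,8R)-3-acetoxy-8-[(tert-butyldimethylsilyl)oxy]-10-oxo-14-norcadina-4,11(13)-dien-12-oate, via vicinal diol 15 (not isolated)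
Conditions: OsO4 (2 mol%), NaIO4 (4 equiv), 2,6-lutidine, 1,4-dioxane/H2O (3:1), rt
Reagents that add atoms: osmium tetroxide (OsO4), O=[Os](=O)(=O)=O; sodium periodate (NaIO4), [Na+].[O-]I(=O)(=O)=O; water, O
Why: Lemieux–Johnson oxidation: OsO4 dihydroxylates the exocyclic 1,1-disubstituted alkene, the most accessible and most electron-rich of the three (the ring A alkene is trisubstituted, flanked by the ring fusion and deactivated by the allylic acetate; the acrylate is electron-poor), and periodate cleaves diol 15 in situ; 2,6-lutidine keeps the medium neutral so that C1, now α to a ketone, and the β-silyloxy group are not endangered.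

Step 12
Reactants: 16 C10 ketone
Product: 17 2-(trimethylsilyl)ethyl (1R,3S,6R,7S,8R,10S)-3-acetoxy-8-[(tert-butyldimethylsilyl)oxy]-10-hydroxycadina-4,11(13)-dien-12-oate
Conditions: MeMgBr (1.5 equiv), CeCl3 (anhydrous, 1.5 equiv), THF, −78 °C
Reagents that add atoms: methylmagnesium bromide (MeMgBr), C[Mg]Br
Why: 1,2-Addition of a methylcerium reagent, which is weakly basic (no enolisation towards C9 and no β-elimination of the C8 silyloxy group) and at −78 °C much faster at the ketone than at the acetate or the acrylate ester; attack comes along the axial direction from the convex α face, anti to the axial C1–C2 bond that covers the β face of ring B, so the methyl group becomes axial (α) and the hydroxyl equatorial (β).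

Step 13
Reactants: 17 tertiary alcohol
Product: 18 2-(trimethylsilyl)ethyl (1R,3S,6R,7S,8R,10S)-3-acetoxy-8,10-dihydroxycadina-4,11(13)-dien-12-oate
Conditions: HF·pyridine, pyridine, THF, 0 °C → rt
Reagents that add atoms: none
Why: Acidic fluoride removes the secondary TBS ether (desilylation) but, unlike fluoride anion, should spare the 2-(trimethylsilyl)ethyl ester; the pyridine buffer protects the allylic acetate and the tertiary alcohol and keeps the trans γ-hydroxy ester from lactonising.

Step 14
Reactants: 19 but-2-yne-1,4-diol
Product: 20 (2E)-2-(tributylstannyl)but-2-ene-1,4-diol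
Conditions: Bu3SnH, PdCl2(PPh3)2 (2 mol%), THF, rt
Reagents that add atoms: tributyltin hydride (Bu3SnH), CCCC[SnH](CCCC)CCCC
Why: Palladium-catalysed hydrostannation (the PdCl2(PPh3)2 precatalyst is reduced by the tin hydride to zerovalent palladium): syn addition of H and Sn to the symmetrical alkyne makes regiochemistry moot and places the two hydroxymethyl groups cis, the geometry of the side chain.

Step 15
Reactants: 20 stannyl diol
Product: 21 2,2-dimethyl-5-(tributylstannyl)-4,7-dihydro-1,3-dioxepine
Conditions: 2,2-dimethoxypropane, PPTS (cat.), CH2Cl2, rt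
Reagents that add atoms: 2,2-dimethoxypropane, COC(C)(C)OC
Why: Acid-catalysed transketalisation: only a cis-disposed 1,4-diol can close the seven-membered acetonide, which protects both alcohols, locks the alkene geometry and gives a compact acid for the hindered esterification.

Step 16
Reactants: 21 stannyl acetonide
Product: 23 2,2-dimethyl-4,7-dihydro-1,3-dioxepine-5-carboxylic acid, via vinyllithium 22 (not isolated)
Conditions: n-BuLi, THF, −78 °C; CO2; then 0.5 M HCl to pH 4, 0 °C
Reagents that add atoms: carbon dioxide, O=C=O
Why: Tin–lithium exchange proceeds with retention at the vinyl carbon and the vinyllithium is trapped by CO2 (carboxylation); −78 °C prevents β-elimination of the allylic oxygen and cautious acidification spares the acetonide.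

Step 17
Reactants: 18 diol; 23 side-chain acid
Product: 24 2-(trimethylsilyl)ethyl (1R,3S,6R,7S,8S,10S)-3-acetoxy-8-[(2,2-dimethyl-4,7-dihydro-1,3-dioxepine-5-carbonyl)oxy]-10-hydroxycadina-4,11(13)-dien-12-oate
Conditions: 23 (2 equiv), PPh3, DIAD, toluene, 0 → 40 °C
Reagents that add atoms: none
Why: Mitsunobu esterification: the equatorial 8β-hydroxyl becomes an alkoxyphosphonium leaving group and is displaced by the carboxylate of 23 in an SN2 reaction with inversion, giving the axial 8α-ester cis to the C7 side chain; the tertiary C10 hydroxyl is inert, and since C8 never carries a free hydroxyl cis to the C12 ester, lactonisation cannot intervene.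

Step 18
Reactants: 24 fully protected ester
Product: 26 (1R,3S,6R,7S,8S,10S)-3-acetoxy-10-hydroxy-8-{[(2E)-4-hydroxy-2-(hydroxymethyl)but-2-enoyl]oxy}cadina-4,11(13)-dien-12-oic acid (CNP0468194.1), via acetonide acid 25 (not isolated)
Conditions: TASF [(Me2N)3S+ Me3SiF2−], DMF, 0 °C → rt; then AcOH/H2O (4:1), 35 °C
Reagents that add atoms: none
Why: Fluoride attacks silicon of the 2-(trimethylsilyl)ethyl ester, which fragments to the carboxylate, ethene and Me3SiF (fluoride-induced β-elimination) while the acetate and the C8 ester stay; dilute acetic acid then hydrolyses the seven-membered acetonide under conditions the allylic acetate, the tertiary alcohol and the α-methylene acid tolerate, and the by-products of this stage are volatile.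

## Compound list

1 | acryloyl chloride | C=CC(Cl)=O | starting material
2 | 2-(trimethylsilyl)ethyl prop-2-enoate | C=CC(=O)OCC[Si](C)(C)C | intermediate
3 | (S)-carvone | CC1=CC[C@@H](CC1=O)C(C)=C | starting material
4 | ethyl glyoxylate | CCOC(=O)C=O | starting material
5 | ethyl (2R)-2-hydroxy-4-[(1S)-4-methyl-5-oxocyclohex-3-en-1-yl]pent-4-enoate | CC1=CC[C@@H](CC1=O)C(=C)C[C@@H](O)C(=O)OCC | intermediate
6 | ethyl (2R)-2-[(tert-butyldimethylsilyl)oxy]-4-[(1S)-4-methyl-5-oxocyclohex-3-en-1-yl]pent-4-enoate | CC1=CC[C@@H](CC1=O)C(=C)C[C@@H](O[Si](C)(C)C(C)(C)C)C(=O)OCC | intermediate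
7 | (2R)-2-[(tert-butyldimethylsilyl)oxy]-4-[(1S)-5-hydroxy-4-methylcyclohex-3-en-1-yl]pent-4-en-1-ol, both epimers at the ring carbinol carbon | CC1=CC[C@@H](CC1O)C(=C)C[C@@H](O[Si](C)(C)C(C)(C)C)CO | intermediate
8 | (2R)-2-[(tert-butyldimethylsilyl)oxy]-4-[(1S)-4-methyl-5-oxocyclohex-3-en-1-yl]pent-4-enal | CC1=CC[C@@H](CC1=O)C(=C)C[C@@H](O[Si](C)(C)C(C)(C)C)C=O | intermediate
9 | 2-(trimethylsilyl)ethyl (3RS,4R)-4-[(tert-butyldimethylsilyl)oxy]-3-hydroxy-2-methylidene-6-[(1S)-4-methyl-5-oxocyclohex-3-en-1-yl]hept-6-enoate | CC1=CC[C@@H](CC1=O)C(=C)C[C@@H](O[Si](C)(C)C(C)(C)C)C(O)C(=C)C(=O)OCC[Si](C)(C)C | intermediate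
10 | 2-(trimethylsilyl)ethyl (2Z,4R)-2-(bromomethyl)-4-[(tert-butyldimethylsilyl)oxy]-6-[(1S)-4-methyl-5-oxocyclohex-3-en-1-yl]hepta-2,6-dienoate (C10 methylene, 8-epi silyloxy group) | CC1=CC[C@@H](CC1=O)C(=C)C[C@@H](O[Si](C)(C)C(C)(C)C)/C=C(\CBr)C(=O)OCC[Si](C)(C)C | intermediate
11 | potassium linear dienolate of 10 (O–C3=C4–C5=C6) | [K+].[O-]C1=C(C)C=C[C@@H](C1)C(=C)C[C@@H](O[Si](C)(C)C(C)(C)C)/C=C(\CBr)C(=O)OCC[Si](C)(C)C | intermediate (not isolated)
12 | 2-(trimethylsilyl)ethyl (1R,6S,7S,8R)-8-[(tert-butyldimethylsilyl)oxy]-3-oxocadina-4,10(14),11(13)-trien-12-oate; cis-fused, H-1, H-6 and the C7 acrylate α, 8-OTBS β | C=C(C(=O)OCC[Si](C)(C)C)[C@@H]1[C@H]2C=C(C)C(=O)C[C@H]2C(=C)C[C@H]1O[Si](C)(C)C(C)(C)C | intermediate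
13 | 2-(trimethylsilyl)ethyl (1R,3S,6S,7S,8R)-8-[(tert-butyldimethylsilyl)oxy]-3-hydroxycadina-4,10(14),11(13)-trien-12-oate; 3β-OH | C=C(C(=O)OCC[Si](C)(C)C)[C@@H]1[C@H]2C=C(C)[C@@H](O)C[C@H]2C(=C)C[C@H]1O[Si](C)(C)C(C)(C)C | intermediate
14 | 2-(trimethylsilyl)ethyl (1R,3S,6S,7S,8R)-3-acetoxy-8-[(tert-butyldimethylsilyl)oxy]cadina-4,10(14),11(13)-trien-12-oate | C=C(C(=O)OCC[Si](C)(C)C)[C@@H]1[C@H]2C=C(C)[C@@H](OC(C)=O)C[C@H]2C(=C)C[C@H]1O[Si](C)(C)C(C)(C)C | intermediate
15 | 2-(trimethylsilyl)ethyl (1R,3S,6R,7S,8R)-3-acetoxy-8-[(tert-butyldimethylsilyl)oxy]-10,14-dihydroxycadina-4,11(13)-dien-12-oate, both C10 epimers | C=C(C(=O)OCC[Si](C)(C)C)[C@@H]1[C@H]2C=C(C)[C@@H](OC(C)=O)C[C@H]2C(O)(CO)C[C@H]1O[Si](C)(C)C(C)(C)C | intermediate (not isolated)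
16 | 2-(trimethylsilyl)ethyl (1R,3S,6R,7S,8R)-3-acetoxy-8-[(tert-butyldimethylsilyl)oxy]-10-oxo-14-norcadina-4,11(13)-dien-12-oate | C=C(C(=O)OCC[Si](C)(C)C)[C@@H]1[C@H]2C=C(C)[C@@H](OC(C)=O)C[C@H]2C(=O)C[C@H]1O[Si](C)(C)C(C)(C)C | intermediate
17 | 2-(trimethylsilyl)ethyl (1R,3S,6R,7S,8R,10S)-3-acetoxy-8-[(tert-butyldimethylsilyl)oxy]-10-hydroxycadina-4,11(13)-dien-12-oate; 10β-OH, 10α-CH3 | C=C(C(=O)OCC[Si](C)(C)C)[C@@H]1[C@H]2C=C(C)[C@@H](OC(C)=O)C[C@H]2[C@@](C)(O)C[C@H]1O[Si](C)(C)C(C)(C)C | intermediate
18 | 2-(trimethylsilyl)ethyl (1R,3S,6R,7S,8R,10S)-3-acetoxy-8,10-dihydroxycadina-4,11(13)-dien-12-oate; 8β-OH | C=C(C(=O)OCC[Si](C)(C)C)[C@@H]1[C@H]2C=C(C)[C@@H](OC(C)=O)C[C@H]2[C@@](C)(O)C[C@H]1O | intermediate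
19 | but-2-yne-1,4-diol | OCC#CCO | starting material
20 | (2E)-2-(tributylstannyl)but-2-ene-1,4-diol (hydroxymethyl groups cis) | OC/C=C(\CO)[Sn](CCCC)(CCCC)CCCC | intermediate
21 | 2,2-dimethyl-5-(tributylstannyl)-4,7-dihydro-1,3-dioxepine | CC1(C)OCC=C(CO1)[Sn](CCCC)(CCCC)CCCC | intermediate
22 | (2,2-dimethyl-4,7-dihydro-1,3-dioxepin-5-yl)lithium | [Li]C1=CCOC(C)(C)OC1 | intermediate (not isolated)
23 | 2,2-dimethyl-4,7-dihydro-1,3-dioxepine-5-carboxylic acid | OC(=O)C1=CCOC(C)(C)OC1 | intermediate
24 | 2-(trimethylsilyl)ethyl (1R,3S,6R,7S,8S,10S)-3-acetoxy-8-[(2,2-dimethyl-4,7-dihydro-1,3-dioxepine-5-carbonyl)oxy]-10-hydroxycadina-4,11(13)-dien-12-oate; 8α-ester | C=C(C(=O)OCC[Si](C)(C)C)[C@@H]1[C@H]2C=C(C)[C@@H](OC(C)=O)C[C@H]2[C@@](C)(O)C[C@@H]1OC(=O)C1=CCOC(C)(C)OC1 | intermediate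
25 | (1R,3S,6R,7S,8S,10S)-3-acetoxy-8-[(2,2-dimethyl-4,7-dihydro-1,3-dioxepine-5-carbonyl)oxy]-10-hydroxycadina-4,11(13)-dien-12-oic acid | C=C(C(=O)O)[C@@H]1[C@H]2C=C(C)[C@@H](OC(C)=O)C[C@H]2[C@@](C)(O)C[C@@H]1OC(=O)C1=CCOC(C)(C)OC1 | intermediate (not isolated)
26 | (1R,3S,6R,7S,8S,10S)-3-acetoxy-10-hydroxy-8-{[(2E)-4-hydroxy-2-(hydroxymethyl)but-2-enoyl]oxy}cadina-4,11(13)-dien-12-oic acid (CNP0468194.1) | C=C(C(=O)O)[C@@H]1[C@H]2C=C(C)[C@@H](OC(C)=O)C[C@H]2[C@@](C)(O)C[C@@H]1OC(=O)/C(=C/CO)CO | target

## Step count and least certain steps

Total: 18 steps (one-pot operations counted once). Longest linear sequence: 14 steps from 3 (steps 2–13, 17, 18). Steps 1 and 14–16 prepare 2 and 23.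

**Step 8 (key step).** The most likely failure is ring closure through C2, the α′ carbon of the cross-conjugated enolate. This would also give a six-membered ring. The two enolates interconvert, so the outcome rests on their populations and intrinsic rates, and a simple enolate carbon is intrinsically more reactive than the γ terminus of a dienolate. Fallback, from 10 back to 12: replace thermodynamic control by kinetic, site-selective deprotonation. Both carbonyl groups of 10 are first complexed with aluminium tris(2,6-diphenylphenoxide), Al(OC6H3Ph2)3 (2.2 equiv, toluene, −78 °C). The bulky aryloxide buries C2 and C4, so LiN(i-Pr)2 (THF, −78 °C) can reach only the C6 hydrogens. The resulting aluminium-bound lithium dienolate of 10 F1 can react only through C6, as in the vinylogous aldol reactions for which this reagent pair is known, and warming to −40 °C should close ring B to 12.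

**Step 17.** The most likely failure is a stalled displacement. The carboxylate has to enter C8 along the axial direction on the α face, where the axial C10 methyl stands 1,3 to it. The alkoxyphosphonium may then divert to acylation with retention, to elimination, or to participation by the C12 ester carbonyl with loss of the silylethyl group. Fallback, from 18 back to 24: an oxidation–directed reduction–acylation sequence that replaces the SN2 event by a hydride delivery directed by the C10 oxygen itself.
- Dess–Martin oxidation (pyridine, CH2Cl2, 0 °C) gives the C8 ketone F2.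
- Evans–Saksena reduction with Me4NBH(OAc)3 (MeCN/AcOH, −30 °C) delivers hydride within the C10-alkoxyborohydride on the β face and gives the 1,3-anti diol, the 8α-alcohol F3.
- F3 is acylated at once with 23 (EDC·HCl, DMAP, CH2Cl2, 0 °C; Steglich esterification) to give 24.
The cost is two more steps, with C7 (α to the ketone) exposed to epimerisation and the free cis γ-hydroxy ester to lactonisation.

**Step 6.** The most likely failure is loss of configuration at C8 by amine-mediated enolisation of the α-silyloxy aldehyde during a slow reaction, or stalling. Fallback, from 8 back to 9: the acrylate unit is delivered as a non-basic vinylaluminium reagent. 2-(Trimethylsilyl)ethyl prop-2-ynoate F4 (from propiolic acid and 2-(trimethylsilyl)ethanol, DCC, DMAP) is hydroaluminated with i-Bu2AlH and N-methylmorpholine N-oxide in THF at 0 °C. The resulting diisobutyl{1-[2-(trimethylsilyl)ethoxycarbonyl]ethenyl}aluminium F5 is added to 8 at −78 °C, where the aldehyde reacts and the enone does not, to give 9.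

**Step 11.** The most likely failure is competing osmylation of the ring A alkene, or epimerisation at C1 once the ketone is formed. Fallback, from 12 back to 16: the cleavage is moved to the enone stage, where the ring A alkene is conjugated and as electron-poor as the acrylate.
- OsO4 (cat.) with N-methylmorpholine N-oxide in acetone/H2O gives the 10,14-diol enone F6.
- Luche reduction (NaBH4, CeCl3·7H2O, MeOH, −78 °C) gives the 3,10,14-triol F7.
- NaIO4 (THF/H2O) cleaves the vicinal diol to the 3-hydroxy 10-ketone F8.
- Ac2O/pyridine gives 16.
This is one step longer than the main sequence.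

**Step 2.** The most likely failure is insufficient control at C8 (a mismatched substrate–catalyst pair, or inhibition of the Lewis acid by the enone carbonyl), or hydrogen transfer from C1 instead of the methyl group. Fallback, from 3 and 4 back to 5: the ene reaction is run with SnCl4 (CH2Cl2, −78 °C) without asymmetric induction. Because 3 is enantiopure, 5 and its (2S)-epimer F9 are diastereomers and are separated. F9 is corrected by Mitsunobu inversion with 4-nitrobenzoic acid (PPh3, DIAD, THF) to the (2R)-4-nitrobenzoate F10, which K2CO3 in EtOH cleaves to 5.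

## Further compounds

F1 | step 8 | lithium linear dienolate of 10, bound to aluminium tris(2,6-diphenylphenoxide) (drawn without the aluminium reagent; not isolated) | [Li+].[O-]C1=C(C)C=C[C@@H](C1)C(=C)C[C@@H](O[Si](C)(C)C(C)(C)C)/C=C(\CBr)C(=O)OCC[Si](C)(C)C
F2 | step 17 | 2-(trimethylsilyl)ethyl (1R,3S,6S,7S,10S)-3-acetoxy-10-hydroxy-8-oxocadina-4,11(13)-dien-12-oate | C=C(C(=O)OCC[Si](C)(C)C)[C@@H]1[C@H]2C=C(C)[C@@H](OC(C)=O)C[C@H]2[C@@](C)(O)CC1=O
F3 | step 17 | 2-(trimethylsilyl)ethyl (1R,3S,6R,7S,8S,10S)-3-acetoxy-8,10-dihydroxycadina-4,11(13)-dien-12-oate (8α-OH) | C=C(C(=O)OCC[Si](C)(C)C)[C@@H]1[C@H]2C=C(C)[C@@H](OC(C)=O)C[C@H]2[C@@](C)(O)C[C@@H]1O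
F4 | step 6 | 2-(trimethylsilyl)ethyl prop-2-ynoate | C#CC(=O)OCC[Si](C)(C)C
F5 | step 6 | diisobutyl{1-[2-(trimethylsilyl)ethoxycarbonyl]ethenyl}aluminium (not isolated) | C=C([Al](CC(C)C)CC(C)C)C(=O)OCC[Si](C)(C)C
F6 | step 11 | 2-(trimethylsilyl)ethyl (1R,6R,7S,8R)-8-[(tert-butyldimethylsilyl)oxy]-10,14-dihydroxy-3-oxocadina-4,11(13)-dien-12-oate, both C10 epimers | C=C(C(=O)OCC[Si](C)(C)C)[C@@H]1[C@H]2C=C(C)C(=O)C[C@H]2C(O)(CO)C[C@H]1O[Si](C)(C)C(C)(C)C
F7 | step 11 | 2-(trimethylsilyl)ethyl (1R,3S,6R,7S,8R)-8-[(tert-butyldimethylsilyl)oxy]-3,10,14-trihydroxycadina-4,11(13)-dien-12-oate, both C10 epimers | C=C(C(=O)OCC[Si](C)(C)C)[C@@H]1[C@H]2C=C(C)[C@@H](O)C[C@H]2C(O)(CO)C[C@H]1O[Si](C)(C)C(C)(C)C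
F8 | step 11 | 2-(trimethylsilyl)ethyl (1R,3S,6R,7S,8R)-8-[(tert-butyldimethylsilyl)oxy]-3-hydroxy-10-oxo-14-norcadina-4,11(13)-dien-12-oate | C=C(C(=O)OCC[Si](C)(C)C)[C@@H]1[C@H]2C=C(C)[C@@H](O)C[C@H]2C(=O)C[C@H]1O[Si](C)(C)C(C)(C)C
F9 | step 2 | ethyl (2S)-2-hydroxy-4-[(1S)-4-methyl-5-oxocyclohex-3-en-1-yl]pent-4-enoate | CC1=CC[C@@H](CC1=O)C(=C)C[C@H](O)C(=O)OCC
F10 | step 2 | ethyl (2R)-4-[(1S)-4-methyl-5-oxocyclohex-3-en-1-yl]-2-[(4-nitrobenzoyl)oxy]pent-4-enoate | CC1=CC[C@@H](CC1=O)C(=C)C[C@@H](OC(=O)c1ccc(cc1)[N+](=O)[O-])C(=O)OCC
A1 | alternative 1 | 2-(trimethylsilyl)ethyl (1(10)E,5E)-3,8-bis[(tert-butyldimethylsilyl)oxy]germacra-1(10),4(15),5,11(13)-tetraen-12-oate (C3, C7, C8 configured as in A2) | C=C(C(=O)OCC[Si](C)(C)C)[C@@H]1/C=C/C(=C)[C@@H](O[Si](C)(C)C(C)(C)C)C/C=C(C)/C[C@@H]1O[Si](C)(C)C(C)(C)C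
A2 | alternative 1 | 2-(trimethylsilyl)ethyl (1R,3S,6R,7S,8S,10S)-3,8-bis[(tert-butyldimethylsilyl)oxy]-10-hydroxycadina-4,11(13)-dien-12-oate | C=C(C(=O)OCC[Si](C)(C)C)[C@@H]1[C@H]2C=C(C)[C@@H](O[Si](C)(C)C(C)(C)C)C[C@H]2[C@@](C)(O)C[C@@H]1O[Si](C)(C)C(C)(C)C
A3 | alternative 2 | 2-(trimethylsilyl)ethyl 9-bromo-3-[(tert-butyldimethylsilyl)oxy]-8,10-dioxo-9,10-secocadina-4,11(13)-dien-12-oate (C1, C3, C6, C7 configured as in A4) | C=C(C(=O)OCC[Si](C)(C)C)[C@H]([C@H]1C=C(C)[C@@H](O[Si](C)(C)C(C)(C)C)C[C@H]1C(C)=O)C(=O)CBr
A4 | alternative 2 | 2-(trimethylsilyl)ethyl (1R,3S,6S,7S,10S)-3-[(tert-butyldimethylsilyl)oxy]-10-hydroxy-8-oxocadina-4,11(13)-dien-12-oate | C=C(C(=O)OCC[Si](C)(C)C)[C@@H]1[C@H]2C=C(C)[C@@H](O[Si](C)(C)C(C)(C)C)C[C@H]2[C@@](C)(O)CC1=O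
A5 | alternative 3 | 2-(trimethylsilyl)ethyl 3-[(tert-butyldimethylsilyl)oxy]-8-oxo-8,9-secocadina-4,10(14),11(13)-trien-12-oate (C1, C3, C6, C7 configured as in A6) | C=C(C(=O)OCC[Si](C)(C)C)[C@H]([C@H]1C=C(C)[C@@H](O[Si](C)(C)C(C)(C)C)C[C@H]1C(C)=C)C=O
A6 | alternative 3 | 2-(trimethylsilyl)ethyl (1R,3S,6S,7S,8S)-3-[(tert-butyldimethylsilyl)oxy]-8-hydroxycadina-4,10(14),11(13)-trien-12-oate | C=C(C(=O)OCC[Si](C)(C)C)[C@@H]1[C@H]2C=C(C)[C@@H](O[Si](C)(C)C(C)(C)C)C[C@H]2C(=C)C[C@@H]1O
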